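**Plan**

Numbering (germacrane): C1 = furanone C=O, C2=C3 = furanone C=C (C3 carries the ring O), C4=C5 = Z-alkene, C6 = acyloxy carbinol, C7/C8 = lactone ring fusion, C10 = quaternary C–O, C12 = lactone C=O, C13 = exocyclic CH2.
Retrosynthesis: cut the C6 ester and the C11=C13 methylene, then both furanone bonds O–C3 and C1–C10 at once, which opens the ten-membered carbocycle and the furanone to seco ynal–methyl ketone 20; then the lactone C–O, C8–C9 (acetone aldol), C6–C7 (anti-aldol) and C3–C4 (Sonogashira).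
Enabling feature: the furanone ring O–C3=C2–C1(=O)–C10 is an acyloin (tertiary C10–O next to the C1 ketone) built into a vinylogous ester (O–C3=C2–C1=O), so C1 can arrive as the acyl anion of an ynal on a C10 methyl ketone and the new C10 alkoxide can close on C3.
Forward ring order: butyrolactone (step 10), then carbocycle and furanone together (step 11), then the exocyclic methylene and the ester.
Stereochemistry: C6/C7 from an Evans magnesium anti-aldol with (R)-4-benzyloxazolidin-2-one, C8 from a D-proline acetone aldol, C10 in the key step (chiral triazolylidene plus the trans-lactone tether), the Z-alkene from hydroalumination/iodination, the epoxide from Sharpless epoxidation with D-(−)-diethyl tartrate.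

Key step: step 11

Remark on the structure: the target is read as 6S,7R,8S,10R with a 4Z alkene, a trans-fused 12,8-lactone and a (2S,3S)-epoxyangelate (carboxyl and 3-methyl cis on the oxirane) at C6.

**Route**

Step 1
Reactants: 1 but-2-yn-1-ol
Product: 3 (Z)-3-iodobut-2-en-1-ol, via cyclic alkenylaluminate 2 (not isolated)
Conditions: NaAlH2(OCH2CH2OCH3)2, THF, 0 → 23 °C; then I2, THF, −78 → 0 °C
Reagents that add atoms: iodine, II
Why: Hydroxyl-directed trans-hydroalumination puts aluminium on C3 in a five-membered aluminate, and iodinolysis with retention should give the Z-iodoalkene that becomes the Z-C4=C5 alkene.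

Step 2
Reactants: 3 (Z)-3-iodobut-2-en-1-ol; 4 3,3-diethoxyprop-1-yne
Product: 5 (Z)-6,6-diethoxy-3-methylhex-2-en-4-yn-1-ol
Conditions: PdCl2(PPh3)2 (3 mol%), CuI (6 mol%), Et3N, THF, 23 °C
Reagents that add atoms: none
Why: Sonogashira coupling of a vinyl iodide proceeds with retention of alkene geometry and tolerates the free alcohol and the acetal.

Step 3
Reactants: 5 (Z)-6,6-diethoxy-3-methylhex-2-en-4-yn-1-ol
Product: 6 (Z)-6,6-diethoxy-3-methylhex-2-en-4-ynal
Conditions: MnO2, CH2Cl2, 23 °C
Reagents that add atoms: none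
Why: Neutral allylic oxidation with MnO2 should give the enal without touching the acetal and without Z/E isomerisation.

Step 4
Reactants: 7 4-tert-butoxy-4-oxobutanoic acid; 8 (R)-4-benzyloxazolidin-2-one
Product: 10 tert-butyl 4-[(4R)-4-benzyl-2-oxooxazolidin-3-yl]-4-oxobutanoate, via mixed pivalic anhydride 9 (not isolated)
Conditions: PivCl, Et3N, THF, −20 °C; then 8, LiCl, −20 → 23 °C
Reagents that add atoms: none
Why: Standard N-acylation of an Evans auxiliary through the mixed pivalic anhydride, with LiCl activating the oxazolidinone.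

Step 5
Reactants: 10 tert-butyl 4-[(4R)-4-benzyl-2-oxooxazolidin-3-yl]-4-oxobutanoate; 6 (Z)-6,6-diethoxy-3-methylhex-2-en-4-ynal
Product: 12 tert-butyl (3S,4S,5Z)-3-{[(4R)-4-benzyl-2-oxooxazolidin-3-yl]carbonyl}-9,9-diethoxy-4-hydroxy-6-methylnon-5-en-7-ynoate, via trimethylsilyl ether 11 (not isolated)
Conditions: MgCl2 (20 mol%), Et3N, Me3SiCl, EtOAc, 23 °C; then 1 M HCl/THF (1:5), 23 °C
Reagents that add atoms: none
Why: Evans magnesium-halide-catalysed anti-aldol of a non-enolisable enal: the chelated Z-enolate should react anti to the benzyl group through a boat transition state, setting C7 and C6 (anti) together.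

Step 6
Reactants: 12 anti-aldol adduct
Product: 13 tert-butyl (3S,4S,5Z)-3-{[(4R)-4-benzyl-2-oxooxazolidin-3-yl]carbonyl}-9,9-diethoxy-6-methyl-4-(triisopropylsilyloxy)non-5-en-7-ynoate
Conditions: i-Pr3SiOTf, 2,6-lutidine, CH2Cl2, −78 °C
Reagents that add atoms: triisopropylsilyl trifluoromethanesulfonate, CC(C)[Si](C(C)C)(C(C)C)OS(=O)(=O)C(F)(F)F
Why: Silyl triflate silylation of a hindered secondary alcohol is fast at −78 °C, where the alkynyl acetal (a poor oxocarbenium precursor) should stay intact; the TIPS ether is chosen to survive the later acid step.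

Step 7
Reactants: 13 silylated imide
Product: 14 tert-butyl (3R,4S,5Z)-9,9-diethoxy-3-(hydroxymethyl)-6-methyl-4-(triisopropylsilyloxy)non-5-en-7-ynoate
Conditions: LiBH4, THF, 0 → 23 °C
Reagents that add atoms: none
Why: Reductive removal of the Evans auxiliary by LiBH4 is selective for the imide over the tert-butyl ester, which is also too hindered to lactonise with the new primary alcohol.

Step 8
Reactants: 14 primary alcohol
Product: 15 tert-butyl (3S,4S,5Z)-9,9-diethoxy-3-formyl-6-methyl-4-(triisopropylsilyloxy)non-5-en-7-ynoate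
Conditions: Dess–Martin periodinane, pyridine, CH2Cl2, 0 °C
Reagents that add atoms: none
Why: Buffered Dess–Martin oxidation gives the α-branched aldehyde (C8) without epimerisation at C7 or loss of the acetal.

Step 9
Reactants: 15 aldehyde; 16 acetone
Product: 17 tert-butyl (3R,4S)-3-[(1S,2Z)-6,6-diethoxy-3-methyl-1-(triisopropylsilyloxy)hex-2-en-4-yn-1-yl]-4-hydroxy-6-oxoheptanoate
Conditions: D-proline (30 mol%), acetone/DMSO (1:4), 4 → 23 °C
Reagents that add atoms: none
Why: Proline-catalysed (List-type enamine) acetone aldol on an α-branched aldehyde: the D-proline enamine should add to the si face of the aldehyde, which is also the Felkin–Anh face, setting C8 (S) and delivering the C10 methyl ketone.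

Step 10
Reactants: 17 β-hydroxy ketone
Product: 20 (4R,5S)-4-[(1S,2Z)-3-methyl-6-oxo-1-(triisopropylsilyloxy)hex-2-en-4-yn-1-yl]-5-(2-oxopropyl)dihydrofuran-2(3H)-one, via hydroxy acid 18 (not isolated), via lactone acetal 19 (not isolated)
Conditions: CF3CO2H, CH2Cl2, 0 °C; then H2O added, 23 °C
Reagents that add atoms: water, O
Why: Acidolysis of the tert-butyl ester, spontaneous γ-lactonisation of the hydroxy acid and hydrolysis of the alkynyl acetal should occur in one pot, with the TIPS ether surviving; the trans-lactone follows from the fixed C7 and C8 centres.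

Step 11
Reactants: 20 seco ynal–methyl ketone
Product: 22 (6S,7R,8S,10R)-3,10-epoxy-1-oxo-6-(triisopropylsilyloxy)germacra-2,4(Z)-dien-12,8-olide, via cyclic hydroxy ynone 21 (not isolated)
Conditions: (5aR,10bS)-2-(pentafluorophenyl)-5a,10b-dihydro-4H,6H-indeno[2,1-b][1,2,4]triazolo[4,3-d][1,4]oxazin-2-ium tetrafluoroborate (20 mol%), i-Pr2NEt (20 mol%), toluene, 40 °C, syringe-pump addition of 20 to 0.002 M
Reagents that add atoms: none
Why: Proposed new method: the triazolylidene adds to the C1 aldehyde of the ynal to give the Breslow (acyl-anion) intermediate, which attacks the C10 methyl ketone and closes the ten-membered carbocycle (10-exo-trig) as the strained cyclic α′-hydroxy ynone 21; after release of the carbene, 5-endo-dig oxa-Michael addition of the tertiary C10–O to C3 closes the furanone, and this irreversible, strain-releasing step drains the reversible benzoin equilibrium. The closest known reaction types are the carbene-catalysed intramolecular aldehyde–ketone crossed benzoin (five- and six-membered rings) and the base- or gold-catalysed cyclisation of α′-hydroxy ynones to 3(2H)-furanones; their merger on an ynal in a medium-ring closure is new. The only new stereocentre, C10, is set when C1 adds to the Si face of the ketone, which the indane wall of the catalyst and the trans-lactone tether at C8 are expected to favour. Selectivity needed: acyl-anion reactivity at C1 instead of homoenolate/redox reactivity at C3, secured by the N-pentafluorophenyl triazolium in aprotic medium and by geometry (C3 attack would put an allene in an eight-membered ring); intramolecular over intermolecular benzoin, secured by slow addition at high dilution; and survival of the β-acyloxy ketone, secured by the weak amine base.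

Step 12
Reactants: 22 bridged furanone lactone
Product: 25 (6S,7R,8S,10R)-3,10-epoxy-1-oxo-6-(triisopropylsilyloxy)germacra-2,4(Z),11(13)-trien-12,8-olide, via Mannich base 23 (not isolated), via methiodide 24 (not isolated)
Conditions: LiN(i-Pr)2, THF, −78 °C; CH2=NMe2+ I−, −78 → 0 °C; then MeI, MeOH, 23 °C; then NaHCO3 (aq), EtOAc, 23 °C
Reagents that add atoms: N,N-dimethylmethyleneiminium iodide (Eschenmoser's salt), C=[N+](C)C.[I-]
Why: Eschenmoser α-methylenation (enolate Mannich reaction, quaternisation, elimination); the lactone α-CH2 is the only acidic site because the C1 ketone has no α-hydrogen, and the C11 centre of 23 is destroyed on elimination.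

Step 13
Reactants: 25 silyl ether
Product: 26 (6S,7S,8S,10R)-3,10-epoxy-6-hydroxy-1-oxogermacra-2,4(Z),11(13)-trien-12,8-olide (same spatial arrangement; the C7 descriptor changes with the free hydroxyl)
Conditions: HF·pyridine, pyridine, THF, 0 → 40 °C
Reagents that add atoms: none
Why: Buffered HF·pyridine desilylation is compatible with the α-methylene lactone and the furanone.

Step 14
Reactants: 27 angelic acid [(Z)-2-methylbut-2-enoic acid]
Product: 28 (Z)-2-methylbut-2-en-1-ol
Conditions: LiAlH4, Et2O, 0 °C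
Reagents that add atoms: none
Why: Hydride reduction of the unsaturated acid to the allylic alcohol should keep the Z geometry.

Step 15
Reactants: 28 (Z)-2-methylbut-2-en-1-ol
Product: 29 [(2R,3S)-2,3-dimethyloxiran-2-yl]methanol
Conditions: Ti(O-i-Pr)4 (10 mol%), D-(−)-diethyl tartrate (12 mol%), t-BuOOH, 4 Å molecular sieves, CH2Cl2, −20 °C
Reagents that add atoms: tert-butyl hydroperoxide, CC(C)(C)OO
Why: Sharpless asymmetric epoxidation; the D-(−)-tartrate catalyst delivers oxygen to the face that gives the 2R,3S epoxy alcohol, and the Z geometry fixes the cis relation of CH2OH and the 3-methyl.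

Step 16
Reactants: 29 epoxy alcohol
Product: 30 (2S,3S)-2,3-dimethyloxirane-2-carboxylic acid
Conditions: RuCl3 hydrate (2 mol%), NaIO4, CH3CN/EtOAc/H2O, 0 → 23 °C
Reagents that add atoms: water, O
Why: Sharpless RuCl3/NaIO4 oxidation takes an epoxy alcohol to the glycidic acid without opening the oxirane; the stereocentres are untouched (the C2 descriptor changes only by priority).

Step 17
Reactants: 30 (2S,3S)-2,3-dimethyloxirane-2-carboxylic acid; 26 C6 alcohol
Product: 32 CNP0258430.4, via mixed anhydride 31 (not isolated)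
Conditions: 2,4,6-trichlorobenzoyl chloride, Et3N, toluene, 23 °C; then 26, DMAP, toluene, 23 °C
Reagents that add atoms: none
Why: Yamaguchi esterification acylates the hindered allylic C6 alcohol with an acid that has no α-hydrogen, so no stereocentre can be lost; acylation should outpace translactonisation.

**Compound list**

1 | but-2-yn-1-ol | CC#CCO | starting material
2 | sodium 2,2-bis(2-methoxyethoxy)-3-methyl-2,5-dihydro-1,2-oxaluminol-2-uide | CC1=CCO[Al-]1(OCCOC)OCCOC.[Na+] | intermediate
3 | (Z)-3-iodobut-2-en-1-ol | OC/C=C(C)\I | intermediate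
4 | 3,3-diethoxyprop-1-yne | C#CC(OCC)OCC | starting material
5 | (Z)-6,6-diethoxy-3-methylhex-2-en-4-yn-1-ol | CCOC(OCC)C#C/C(C)=C\CO | intermediate
6 | (Z)-6,6-diethoxy-3-methylhex-2-en-4-ynal | CCOC(OCC)C#C/C(C)=C\C=O | intermediate
7 | 4-tert-butoxy-4-oxobutanoic acid | CC(C)(C)OC(=O)CCC(=O)O | starting material
8 | (R)-4-benzyloxazolidin-2-one | O=C1N[C@H](Cc2ccccc2)CO1 | starting material
9 | 4-tert-butoxy-4-oxobutanoic pivalic anhydride | CC(C)(C)OC(=O)CCC(=O)OC(=O)C(C)(C)C | intermediate
10 | tert-butyl 4-[(4R)-4-benzyl-2-oxooxazolidin-3-yl]-4-oxobutanoate | CC(C)(C)OC(=O)CCC(=O)N1[C@H](Cc2ccccc2)COC1=O | intermediate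
11 | 4-O-trimethylsilyl ether of 12 (3S,4S,5Z) | O=C([C@@H](CC(=O)OC(C)(C)C)[C@@H](O[Si](C)(C)C)/C=C(C)\C#CC(OCC)OCC)N1[C@H](Cc2ccccc2)COC1=O | intermediate
12 | tert-butyl (3S,4S,5Z)-3-{[(4R)-4-benzyl-2-oxooxazolidin-3-yl]carbonyl}-9,9-diethoxy-4-hydroxy-6-methylnon-5-en-7-ynoate | O=C([C@@H](CC(=O)OC(C)(C)C)[C@@H](O)/C=C(C)\C#CC(OCC)OCC)N1[C@H](Cc2ccccc2)COC1=O | intermediate
13 | tert-butyl (3S,4S,5Z)-3-{[(4R)-4-benzyl-2-oxooxazolidin-3-yl]carbonyl}-9,9-diethoxy-6-methyl-4-(triisopropylsilyloxy)non-5-en-7-ynoate | O=C([C@@H](CC(=O)OC(C)(C)C)[C@@H](O[Si](C(C)C)(C(C)C)C(C)C)/C=C(C)\C#CC(OCC)OCC)N1[C@H](Cc2ccccc2)COC1=O | intermediate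
14 | tert-butyl (3R,4S,5Z)-9,9-diethoxy-3-(hydroxymethyl)-6-methyl-4-(triisopropylsilyloxy)non-5-en-7-ynoate | OC[C@@H](CC(=O)OC(C)(C)C)[C@@H](O[Si](C(C)C)(C(C)C)C(C)C)/C=C(C)\C#CC(OCC)OCC | intermediate
15 | tert-butyl (3S,4S,5Z)-9,9-diethoxy-3-formyl-6-methyl-4-(triisopropylsilyloxy)non-5-en-7-ynoate | O=C[C@@H](CC(=O)OC(C)(C)C)[C@@H](O[Si](C(C)C)(C(C)C)C(C)C)/C=C(C)\C#CC(OCC)OCC | intermediate
16 | acetone | CC(C)=O | starting material
17 | tert-butyl (3R,4S)-3-[(1S,2Z)-6,6-diethoxy-3-methyl-1-(triisopropylsilyloxy)hex-2-en-4-yn-1-yl]-4-hydroxy-6-oxoheptanoate | CC(=O)C[C@H](O)[C@@H](CC(=O)OC(C)(C)C)[C@@H](O[Si](C(C)C)(C(C)C)C(C)C)/C=C(C)\C#CC(OCC)OCC | intermediate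
18 | (3R,4S)-3-[(1S,2Z)-6,6-diethoxy-3-methyl-1-(triisopropylsilyloxy)hex-2-en-4-yn-1-yl]-4-hydroxy-6-oxoheptanoic acid | CC(=O)C[C@H](O)[C@@H](CC(=O)O)[C@@H](O[Si](C(C)C)(C(C)C)C(C)C)/C=C(C)\C#CC(OCC)OCC | intermediate
19 | (4R,5S)-4-[(1S,2Z)-6,6-diethoxy-3-methyl-1-(triisopropylsilyloxy)hex-2-en-4-yn-1-yl]-5-(2-oxopropyl)dihydrofuran-2(3H)-one | CC(=O)C[C@@H]1OC(=O)C[C@H]1[C@@H](O[Si](C(C)C)(C(C)C)C(C)C)/C=C(C)\C#CC(OCC)OCC | intermediate
20 | (4R,5S)-4-[(1S,2Z)-3-methyl-6-oxo-1-(triisopropylsilyloxy)hex-2-en-4-yn-1-yl]-5-(2-oxopropyl)dihydrofuran-2(3H)-one | CC(=O)C[C@@H]1OC(=O)C[C@H]1[C@@H](O[Si](C(C)C)(C(C)C)C(C)C)/C=C(C)\C#CC=O | intermediate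
21 | (6S,7R,8S,10R)-10-hydroxy-1-oxo-6-(triisopropylsilyloxy)germacr-4(Z)-en-2-yn-12,8-olide | C1C(=O)O[C@H]2C[C@@](C)(O)C(=O)C#C/C(C)=C\[C@H](O[Si](C(C)C)(C(C)C)C(C)C)[C@H]12 | intermediate
22 | (6S,7R,8S,10R)-3,10-epoxy-1-oxo-6-(triisopropylsilyloxy)germacra-2,4(Z)-dien-12,8-olide | C1C(=O)O[C@H]2C[C@@]3(C)OC(=CC3=O)/C(C)=C\[C@H](O[Si](C(C)C)(C(C)C)C(C)C)[C@H]12 | intermediate
23 | (11S)-13-(dimethylamino) derivative of 22 (Mannich base, CH2NMe2 trans to C6 on the lactone) | CN(C)C[C@H]1C(=O)O[C@H]2C[C@@]3(C)OC(=CC3=O)/C(C)=C\[C@H](O[Si](C(C)C)(C(C)C)C(C)C)[C@H]12 | intermediate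
24 | N-methyl ammonium iodide of 23 | C[N+](C)(C)C[C@H]1C(=O)O[C@H]2C[C@@]3(C)OC(=CC3=O)/C(C)=C\[C@H](O[Si](C(C)C)(C(C)C)C(C)C)[C@H]12.[I-] | intermediate
25 | (6S,7R,8S,10R)-3,10-epoxy-1-oxo-6-(triisopropylsilyloxy)germacra-2,4(Z),11(13)-trien-12,8-olide | C=C1C(=O)O[C@H]2C[C@@]3(C)OC(=CC3=O)/C(C)=C\[C@H](O[Si](C(C)C)(C(C)C)C(C)C)[C@H]12 | intermediate
26 | (6S,7S,8S,10R)-3,10-epoxy-6-hydroxy-1-oxogermacra-2,4(Z),11(13)-trien-12,8-olide | C=C1C(=O)O[C@H]2C[C@@]3(C)OC(=CC3=O)/C(C)=C\[C@H](O)[C@H]12 | intermediate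
27 | angelic acid, (Z)-2-methylbut-2-enoic acid | C/C=C(C)\C(=O)O | starting material
28 | (Z)-2-methylbut-2-en-1-ol | C/C=C(C)\CO | intermediate
29 | [(2R,3S)-2,3-dimethyloxiran-2-yl]methanol | OC[C@@]1(C)O[C@H]1C | intermediate
30 | (2S,3S)-2,3-dimethyloxirane-2-carboxylic acid | OC(=O)[C@@]1(C)O[C@H]1C | intermediate
31 | (2S,3S)-2,3-dimethyloxirane-2-carboxylic 2,4,6-trichlorobenzoic anhydride | O=C(OC(=O)[C@@]1(C)O[C@H]1C)c1c(Cl)cc(Cl)cc1Cl | intermediate
32 | CNP0258430.4, (6S,7R,8S,10R)-6-[(2S,3S)-2,3-dimethyloxirane-2-carbonyloxy]-3,10-epoxy-1-oxogermacra-2,4(Z),11(13)-trien-12,8-olide | C=C1C(=O)O[C@H]2C[C@@]3(C)OC(=CC3=O)/C(C)=C\[C@H](OC(=O)[C@@]3(C)O[C@H]3C)[C@H]12 | target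

**Step count and risks**

Total steps: 17. Longest linear sequence: 13 (steps 1–3, 5–13, 17).

Steps most likely to fail:

1. Step 11 (proposed new method). What may go wrong: protonation of the Breslow intermediate at C3 (internal redox to an acyl azolium) instead of C1–C10 closure; addition to the wrong face of the C10 ketone; base-induced β-elimination of the lactone carboxylate from the methyl ketone; oligomerisation. Fallback with known chemistry, setting out from 20 and coming back at 22: a SmI2-mediated intramolecular ketyl–carbonyl (pinacol) coupling of the aldehyde and the ketone (THF, −78 °C, high dilution) should give the ten-membered (1S,6S,7R,8S,10R)-1,10-dihydroxy-6-(triisopropylsilyloxy)germacr-4(Z)-en-2-yn-12,8-olide F1 (the C1 centre is erased next). MnO2 oxidation of its secondary propargylic alcohol gives the α′-hydroxy ynone 21, and AuCl3 (5 mol%, CH2Cl2) closes it 5-endo-dig to 22.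

2. Step 5. What may go wrong: Z to E isomerisation of the enal under the amine/Lewis acid conditions, and erosion of anti selectivity in the boat transition state. Fallback, setting out from 6 and coming back at 15: an L-proline-catalysed direct cross-aldol with commercial tert-butyl 4-oxobutanoate as the enamine donor (DMF, 4 °C, slow addition of the donor) attacks the re face of 6. It should give tert-butyl (3S,4S,5Z)-9,9-diethoxy-3-formyl-4-hydroxy-6-methylnon-5-en-7-ynoate F2, the anti hydroxy aldehyde. Silylation with i-Pr3SiOTf/2,6-lutidine gives 15, which also removes steps 6–8.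

3. Step 9. What may go wrong: epimerisation at C7 through enamine formation of the α-branched aldehyde, β-elimination of the silyloxy group, or mismatched double induction. Fallback, setting out from 15 and coming back at 17: a Mukaiyama aldol with 2-(trimethylsilyloxy)propene and BF3·OEt2 (CH2Cl2, −78 °C) under substrate control (Felkin–Anh addition reinforced by 1,3-anti induction from the C6 silyloxy group) gives 17 directly; no new compound arises (F0).

**Further compounds**

F1 | step 11 | (1S,6S,7R,8S,10R)-1,10-dihydroxy-6-(triisopropylsilyloxy)germacr-4(Z)-en-2-yn-12,8-olide | C1C(=O)O[C@H]2C[C@@](C)(O)[C@@H](O)C#C/C(C)=C\[C@H](O[Si](C(C)C)(C(C)C)C(C)C)[C@H]12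
F2 | step 5 | tert-butyl (3S,4S,5Z)-9,9-diethoxy-3-formyl-4-hydroxy-6-methylnon-5-en-7-ynoate | O=C[C@@H](CC(=O)OC(C)(C)C)[C@@H](O)/C=C(C)\C#CC(OCC)OCC
F0 | step 9 | none | none
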